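## Retrosynthetic overview

1. The route rests on the trans-fused decalin of the target: ring A (C1–C5, C10) and ring B (C5–C10) share the C5–C10 bond, carry four adjacent stereocentres (C4, C5, C10, C9) and an exocyclic C8=C17 alkene. This pattern maps onto a chair–chair folded open-chain (E,E) epoxy diene.
2. Late stage: the C13 tertiary allylic 1,2-diol comes from palladium-catalysed enantioselective hydrolysis of a 13,16-epoxy-14-ene, made from a vinyl ketone and before that the C13 ester. The C18 ester comes from a C18 silyl ether, and C3–H from C3–OH by radical deoxygenation.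
3. Key disconnection: the C4–C5 and C9–C10 bonds, formed in one epoxide-opened cation–olefin cascade that closes ring A first and ring B second and is ended by a C17 allylsilane.
4. The precursor is assembled from geranyl acetate (C1–C6, C10, C18–C20; SeO2 oxidation, asymmetric epoxidation), methyl acetoacetate (C7–C9, C11), (trimethylsilyl)methylmagnesium chloride (C17) and methyl acetate (C12, C13).

Key step: step 12

Remark on numbering and abbreviations: labdane numbering is used (C11–C16 side chain on C9, C17 on C8, C18 equatorial and C19 axial on C4, C20 on C10); the skeleton is of the ent-labdane series; TBDPS = tert-butyl(diphenyl)silyl, TBS = tert-butyl(dimethyl)silyl, PMB = 4-methoxybenzyl.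

Assumption: the (1S,2S) enantiomer of the bis(2-diphenylphosphinobenzamide) ligand is taken to deliver oxygen to the C13 face that gives 13R; the sense is to be checked first on 2-methyl-2-vinyloxirane and the (1R,2R) ligand used instead if it is opposite.

## Route

Step 1
Reactants: 1 geranyl acetate
Product: 2 (2E,6E)-8-hydroxygeranyl acetate
Conditions: SeO2 (cat.), t-BuOOH, salicylic acid (cat.), CH2Cl2, rt
Reagents that add atoms: tert-butyl hydroperoxide, CC(C)(C)OO
Why: Selenium dioxide allylic oxidation (ene reaction, then [2,3]-sigmatropic shift) should hydroxylate the (E)-methyl group of the electron-richer terminal alkene, the alkene next to the acetate being deactivated.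

Step 2
Reactants: 2 (2E,6E)-8-hydroxygeranyl acetate
Product: 3 (6R,7R)-epoxy alcohol (2E)-5-[(2R,3R)-3-(hydroxymethyl)-3-methyloxiran-2-yl]-3-methylpent-2-en-1-yl acetate
Conditions: Ti(OiPr)4 (cat.), diethyl D-(−)-tartrate (cat.), t-BuOOH, 4 Å molecular sieves, CH2Cl2, −20 °C
Reagents that add atoms: tert-butyl hydroperoxide, CC(C)(C)OO
Why: Sharpless asymmetric epoxidation acts only on the alkene of the free allylic alcohol, and D-(−)-tartrate should give the (2R,3R) oxirane (mirror image of the (2S,3S) oxiranes that L-(+)-tartrate gives with (E)-2-methylalk-2-en-1-ols), which sets C3 and C4 with C18 trans to C2.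

Step 3
Reactants: 3 (6R,7R)-epoxy alcohol
Product: 4 TBDPS ether of 3
Conditions: TBDPSCl, imidazole, CH2Cl2, 0 °C → rt
Reagents that add atoms: tert-butyl(chloro)diphenylsilane, CC(C)(C)[Si](Cl)(c1ccccc1)c1ccccc1
Why: Silyl ether protection of the primary alcohol masks the C18 oxygen as a bulky, poorly chelating group that should withstand base, organometallic reagents and the Lewis acid of step 12.

Step 4
Reactants: 4 TBDPS ether acetate
Product: 5 allylic alcohol (2E)-5-[(2R,3R)-3-(TBDPS-oxymethyl)-3-methyloxiran-2-yl]-3-methylpent-2-en-1-ol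
Conditions: K2CO3 (cat.), MeOH, 0 °C → rt
Reagents that add atoms: none
Why: Base-catalysed transesterification (methanolysis of the acetate) frees the allylic alcohol without touching the oxirane or the silyl ether.

Step 5
Reactants: 5 allylic alcohol
Product: 7 allylic bromide, via allylic mesylate 6 (not isolated)
Conditions: MsCl, Et3N, THF, −45 °C; then LiBr, THF, 0 °C
Reagents that add atoms: lithium bromide, [Li+].[Br-]; methanesulfonyl chloride, CS(=O)(=O)Cl (its atoms stay in 6 only)
Why: Mesylation followed by SN2 displacement with bromide gives the primary allylic bromide under non-acidic conditions that spare the oxirane.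

Step 6
Reactants: 7 allylic bromide; 8 methyl acetoacetate
Product: 10 β-keto ester methyl (6E)-7-methyl-3-oxo-9-[(2R,3R)-3-(TBDPS-oxymethyl)-3-methyloxiran-2-yl]non-6-enoate, via methyl acetoacetate dianion 9 (not isolated)
Conditions: 8, NaH then n-BuLi, THF, 0 °C; then 7, 0 °C; aqueous work-up
Reagents that add atoms: methyl acetoacetate (8), COC(=O)CC(C)=O
Why: In this acetoacetate dianion alkylation the more basic γ-carbanion attacks the allylic bromide by SN2 and brings in C7, C8, C9 and C11.

Step 7
Reactants: 10 β-keto ester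
Product: 12 (Z)-enol triflate methyl (2Z,6E)-7-methyl-9-[(2R,3R)-3-(TBDPS-oxymethyl)-3-methyloxiran-2-yl]-3-(trifluoromethylsulfonyloxy)nona-2,6-dienoate, via potassium enolate 11 (not isolated)
Conditions: KN(SiMe3)2, THF, −78 °C; then PhNTf2, −78 → 0 °C
Reagents that add atoms: N-phenylbis(trifluoromethanesulfonimide), O=S(=O)(N(c1ccccc1)S(=O)(=O)C(F)(F)F)C(F)(F)F
Why: Enol triflate formation on the chelated (Z)-enolate keeps the enolate geometry, so that C7 should end trans to the ester carbon C11.

Step 8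
Reactants: 12 (Z)-enol triflate; 13 (trimethylsilyl)methylmagnesium chloride
Product: 14 allylsilane enoate methyl (2Z,6E)-7-methyl-9-[(2R,3R)-3-(TBDPS-oxymethyl)-3-methyloxiran-2-yl]-3-[(trimethylsilyl)methyl]nona-2,6-dienoate
Conditions: Pd(PPh3)4 (cat.), Et2O/THF, 0 °C → rt
Reagents that add atoms: (trimethylsilyl)methylmagnesium chloride (13), C[Si](C)(C)C[Mg]Cl
Why: Kumada–Corriu cross-coupling at zerovalent palladium proceeds with retention of alkene geometry on the activated enol triflate and should outrun attack of the weakly nucleophilic Grignard reagent on ester or oxirane, installing C17 as CH2SiMe3.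

Step 9
Reactants: 14 allylsilane enoate
Product: 15 allylic alcohol (2Z,6E)-7-methyl-9-[(2R,3R)-3-(TBDPS-oxymethyl)-3-methyloxiran-2-yl]-3-[(trimethylsilyl)methyl]nona-2,6-dien-1-ol
Conditions: i-Bu2AlH, CH2Cl2, −78 °C; aq. potassium sodium tartrate
Reagents that add atoms: none
Why: 1,2-Reduction of the conjugated ester by the aluminium hydride at low temperature gives the allylic alcohol and should leave oxirane, allylsilane and silyl ether alone.

Step 10
Reactants: 15 allylic alcohol
Product: 17 allylic bromide, via allylic mesylate 16 (not isolated)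
Conditions: MsCl, Et3N, THF, −45 °C; then LiBr, THF, 0 °C; used at once
Reagents that add atoms: lithium bromide, [Li+].[Br-]; methanesulfonyl chloride, CS(=O)(=O)Cl (its atoms stay in 16 only)
Why: Mesylation and SN2 displacement by bromide avoid the ionising or acidic conditions that would trigger 1,4-loss of silicon from this γ-silyl allylic system.

Step 11
Reactants: 17 allylic bromide; 18 methyl acetate
Product: 20 cyclisation precursor methyl (4Z,8E)-9-methyl-11-[(2R,3R)-3-(TBDPS-oxymethyl)-3-methyloxiran-2-yl]-5-[(trimethylsilyl)methyl]undeca-4,8-dienoate, via methyl acetate lithium enolate 19 (not isolated)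
Conditions: 18, LiN(i-Pr)2, THF, −78 °C; then 17, DMPU, −78 → −40 °C
Reagents that add atoms: methyl acetate (18), COC(C)=O
Why: SN2 alkylation of the ester enolate at the primary allylic carbon adds C12 and C13 without allylic transposition, excess enolate at low temperature holding back Claisen condensation.

Step 12
Reactants: 20 cyclisation precursor
Product: 21 bicyclic hydroxy ester methyl (3R,4S,5S,9R,10S)-3-hydroxy-18-(TBDPS-oxy)-14,15,16-trinorlabd-8(17)-en-13-oate
Conditions: MeAlCl2 (excess), CH2Cl2, −94 → −78 °C; then Et3N, aq. MeOH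
Reagents that add atoms: none
Why: Aluminium coordination at the oxirane oxygen polarises the C4–O bond, backside attack of the C5=C10 π bond on the tertiary carbon C4 forms the C4–C5 bond with inversion, C9 of the allylsilane then bonds to the electron-poor C10, and chloride-assisted loss of Me3Si from the β-silyl cation at C8 leaves the C8=C17 double bond. The closest known reaction type is the Lewis acid-promoted, epoxide-initiated cation–olefin polycyclisation with allylsilane termination. Ring A (C1–C5, C10) closes in the 6-endo mode through a chair by the C4–C5 bond, and ring B (C5–C10) closes in the 6-endo mode through a second chair by the C9–C10 bond. C4 is set by inversion at the oxirane carbon, which places C18 (trans to C2 on the oxirane) equatorial and C19 axial, and the retained (3R) C–O bond, equatorial in the chair, fixes the absolute sense of the fold; C5 and C10 follow from anti addition across the E C5=C10 alkene (H5 and C20 trans-diaxial, trans ring fusion), and C9 from the trans backbone of the C8=C9 alkene, which holds C11 equatorial. The step needs Markovnikov 6-endo closure at both alkenes, secured by the trisubstituted pattern that places cationic character on C10 and then C8, and a single alkene regioisomer, secured by the CH2SiMe3 group because silicon loss should be faster than proton loss toward C7 or C9 or capture by the ester. The ester and the bulky silyl ether are weaker ligands than the oxirane but still bind aluminium, hence the excess of Lewis acid at very low temperature.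

Step 13
Reactants: 21 bicyclic hydroxy ester
Product: 22 C3 O-(imidazol-1-ylthiocarbonyl) derivative of 21
Conditions: 1,1'-thiocarbonyldiimidazole, DMAP (cat.), ClCH2CH2Cl, reflux
Reagents that add atoms: 1,1'-thiocarbonyldiimidazole, S=C(n1ccnc1)n1ccnc1
Why: Thioacylation of the equatorial secondary alcohol gives the thiocarbonyl derivative for Barton–McCombie deoxygenation without the strong base that a xanthate would need beside the enolisable ester.

Step 14
Reactants: 22 thiocarbonyl imidazolide
Product: 23 methyl (4S,5S,9R,10S)-18-(TBDPS-oxy)-14,15,16-trinorlabd-8(17)-en-13-oate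
Conditions: Bu3SnH, AIBN (cat.), toluene, 100 °C
Reagents that add atoms: none
Why: In the Barton–McCombie radical deoxygenation the stannyl radical adds to sulfur, β-scission gives the secondary C3 radical, and hydrogen transfer from the stannane reduces it, the C8=C17 alkene being out of reach of the ring A radical.

Step 15
Reactants: 23 deoxygenated ester
Product: 24 Weinreb amide (4S,5S,9R,10S)-N-methoxy-N-methyl-18-(TBDPS-oxy)-14,15,16-trinorlabd-8(17)-en-13-amide
Conditions: MeNH(OMe)·HCl, i-PrMgCl, THF, −20 → 0 °C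
Reagents that add atoms: N,O-dimethylhydroxylamine hydrochloride, CNOC.Cl
Why: Weinreb amidation with the magnesium amide converts the only ester present at this stage, so the later C18 ester never competes.

Step 16
Reactants: 24 Weinreb amide silyl ether
Product: 25 C18 primary alcohol
Conditions: Bu4NF, THF, rt → 50 °C
Reagents that add atoms: none
Why: Fluoride-induced desilylation frees the neopentyl C18 alcohol and leaves amide and alkene untouched.

Step 17
Reactants: 25 C18 alcohol
Product: 26 C18 aldehyde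
Conditions: Dess–Martin periodinane, CH2Cl2, 0 °C → rt
Reagents that add atoms: none
Why: Dess–Martin oxidation gives the non-enolisable neopentyl aldehyde under conditions that do not disturb the exocyclic alkene.

Step 18
Reactants: 26 C18 aldehyde
Product: 27 C18 carboxylic acid
Conditions: NaClO2, NaH2PO4, 2-methyl-2-butene, t-BuOH/H2O, rt
Reagents that add atoms: sodium chlorite, [Na+].[O-]Cl=O
Why: Pinnick oxidation converts the aldehyde into the acid while 2-methyl-2-butene takes up the hypochlorous acid that would otherwise chlorinate the C8=C17 alkene.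

Step 19
Reactants: 27 C18 carboxylic acid
Product: 28 methyl (4S,5S,9R,10S)-13-[methoxy(methyl)amino]-13-oxo-14,15,16-trinorlabd-8(17)-en-18-oate
Conditions: MeI, K2CO3, DMF, rt
Reagents that add atoms: iodomethane, CI
Why: O-Alkylation of the carboxylate (SN2 at the methyl carbon) esterifies the hindered acid because no attack at the crowded carbonyl carbon is required.

Step 20
Reactants: 28 Weinreb amide methyl ester
Product: 29 vinyl ketone methyl (4S,5S,9R,10S)-13-oxo-16-norlabda-8(17),14-dien-18-oate
Conditions: CH2=CHMgBr, THF, −78 → 0 °C; inverse quench into cold 1 M HCl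
Reagents that add atoms: vinylmagnesium bromide, C=C[Mg]Br
Why: In the Weinreb ketone synthesis the Grignard reagent adds once to give a stable magnesium chelate, the quaternary C4 ester is too hindered to compete, and the acidic inverse quench keeps the released amine from adding to the enone.

Step 21
Reactants: 29 vinyl ketone
Product: 30 vinyl epoxide methyl (4S,5S,9R,10S,13RS)-13,16-epoxylabda-8(17),14-dien-18-oate
Conditions: trimethylsulfonium iodide, n-BuLi, THF, −10 °C; then 29, −78 → 0 °C
Reagents that add atoms: trimethylsulfonium iodide, C[S+](C)C.[I-]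
Why: In the Corey–Chaykovsky epoxidation the unstabilised sulfonium ylide should add irreversibly to the carbonyl carbon and the betaine close to the oxirane (C16 added); both C13 epimers are expected and both are carried on.

Step 22
Reactants: 30 vinyl epoxide (both C13 epimers)
Product: 31 methyl (4S,5S,9R,10S,13R)-13,16-dihydroxylabda-8(17),14-dien-18-oate
Conditions: Pd2(dba)3·CHCl3 (cat.), (1S,2S)-N,N'-bis[2-(diphenylphosphino)benzoyl]cyclohexane-1,2-diamine (cat.), BEt3 (cat.), NaHCO3, CH2Cl2/H2O, rt
Reagents that add atoms: water, O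
Why: In this Tsuji–Trost-type dynamic kinetic asymmetric substitution, zerovalent palladium ionises both epimers to π-allyl complexes that should interconvert by π–σ–π faster than they are trapped, the alkoxide-bound boron and hydrogencarbonate (an oxygen carrier that is re-formed, water being the net reagent) direct oxygen to the branched carbon C13, and the chiral ligand sets C13.

## Compound list

1 | geranyl acetate, (2E)-3,7-dimethylocta-2,6-dien-1-yl acetate | CC(C)=CCC/C(C)=C/COC(C)=O | starting material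
2 | (2E,6E)-8-hydroxy-3,7-dimethylocta-2,6-dien-1-yl acetate | OC/C(C)=C/CC/C(C)=C/COC(C)=O | intermediate
3 | (2E)-5-[(2R,3R)-3-(hydroxymethyl)-3-methyloxiran-2-yl]-3-methylpent-2-en-1-yl acetate | OC[C@@]1(C)O[C@@H]1CC/C(C)=C/COC(C)=O | intermediate
4 | (2E)-5-[(2R,3R)-3-(TBDPS-oxymethyl)-3-methyloxiran-2-yl]-3-methylpent-2-en-1-yl acetate | CC(C)(C)[Si](c1ccccc1)(c1ccccc1)OC[C@@]1(C)O[C@@H]1CC/C(C)=C/COC(C)=O | intermediate
5 | (2E)-5-[(2R,3R)-3-(TBDPS-oxymethyl)-3-methyloxiran-2-yl]-3-methylpent-2-en-1-ol | CC(C)(C)[Si](c1ccccc1)(c1ccccc1)OC[C@@]1(C)O[C@@H]1CC/C(C)=C/CO | intermediate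
6 | methanesulfonate of 5 | CC(C)(C)[Si](c1ccccc1)(c1ccccc1)OC[C@@]1(C)O[C@@H]1CC/C(C)=C/COS(C)(=O)=O | intermediate (not isolated)
7 | tert-butyl({(2R,3R)-3-[(3E)-5-bromo-3-methylpent-3-en-1-yl]-2-methyloxiran-2-yl}methoxy)diphenylsilane | CC(C)(C)[Si](c1ccccc1)(c1ccccc1)OC[C@@]1(C)O[C@@H]1CC/C(C)=C/CBr | intermediate
8 | methyl acetoacetate | COC(=O)CC(C)=O | starting material
9 | methyl acetoacetate dianion (sodium lithium salt) | [Na+].[Li+].[CH2-]C(=O)[CH-]C(=O)OC | intermediate (not isolated)
10 | methyl (6E)-7-methyl-3-oxo-9-[(2R,3R)-3-(TBDPS-oxymethyl)-3-methyloxiran-2-yl]non-6-enoate | CC(C)(C)[Si](c1ccccc1)(c1ccccc1)OC[C@@]1(C)O[C@@H]1CC/C(C)=C/CCC(=O)CC(=O)OC | intermediate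
11 | potassium (Z)-enolate of 10 | [K+].CC(C)(C)[Si](c1ccccc1)(c1ccccc1)OC[C@@]1(C)O[C@@H]1CC/C(C)=C/CC/C([O-])=C/C(=O)OC | intermediate (not isolated)
12 | methyl (2Z,6E)-7-methyl-9-[(2R,3R)-3-(TBDPS-oxymethyl)-3-methyloxiran-2-yl]-3-(trifluoromethylsulfonyloxy)nona-2,6-dienoate | CC(C)(C)[Si](c1ccccc1)(c1ccccc1)OC[C@@]1(C)O[C@@H]1CC/C(C)=C/CC/C(OS(=O)(=O)C(F)(F)F)=C/C(=O)OC | intermediate
13 | (trimethylsilyl)methylmagnesium chloride | C[Si](C)(C)C[Mg]Cl | starting material
14 | methyl (2Z,6E)-7-methyl-9-[(2R,3R)-3-(TBDPS-oxymethyl)-3-methyloxiran-2-yl]-3-[(trimethylsilyl)methyl]nona-2,6-dienoate | CC(C)(C)[Si](c1ccccc1)(c1ccccc1)OC[C@@]1(C)O[C@@H]1CC/C(C)=C/CC/C(C[Si](C)(C)C)=C/C(=O)OC | intermediate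
15 | (2Z,6E)-7-methyl-9-[(2R,3R)-3-(TBDPS-oxymethyl)-3-methyloxiran-2-yl]-3-[(trimethylsilyl)methyl]nona-2,6-dien-1-ol | CC(C)(C)[Si](c1ccccc1)(c1ccccc1)OC[C@@]1(C)O[C@@H]1CC/C(C)=C/CC/C(C[Si](C)(C)C)=C/CO | intermediate
16 | methanesulfonate of 15 | CC(C)(C)[Si](c1ccccc1)(c1ccccc1)OC[C@@]1(C)O[C@@H]1CC/C(C)=C/CC/C(C[Si](C)(C)C)=C/COS(C)(=O)=O | intermediate (not isolated)
17 | tert-butyl({(2R,3R)-3-[(3E,7Z)-9-bromo-3-methyl-7-[(trimethylsilyl)methyl]nona-3,7-dien-1-yl]-2-methyloxiran-2-yl}methoxy)diphenylsilane | CC(C)(C)[Si](c1ccccc1)(c1ccccc1)OC[C@@]1(C)O[C@@H]1CC/C(C)=C/CC/C(C[Si](C)(C)C)=C/CBr | intermediate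
18 | methyl acetate | COC(C)=O | starting material
19 | lithium enolate of methyl acetate | [Li+].[O-]C(=C)OC | intermediate (not isolated)
20 | methyl (4Z,8E)-9-methyl-11-[(2R,3R)-3-(TBDPS-oxymethyl)-3-methyloxiran-2-yl]-5-[(trimethylsilyl)methyl]undeca-4,8-dienoate (backbone all-trans) | CC(C)(C)[Si](c1ccccc1)(c1ccccc1)OC[C@@]1(C)O[C@@H]1CC/C(C)=C/CC/C(C[Si](C)(C)C)=C/CCC(=O)OC | intermediate
21 | methyl (3R,4S,5S,9R,10S)-3-hydroxy-18-(TBDPS-oxy)-14,15,16-trinorlabd-8(17)-en-13-oate (trans-decalin; 3-OH and C18 equatorial, C19 and C20 axial and syn) | COC(=O)CC[C@@H]1C(=C)CC[C@H]2[C@@]1(C)CC[C@@H](O)[C@]2(C)CO[Si](c3ccccc3)(c3ccccc3)C(C)(C)C | intermediate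
22 | 3-O-(1H-imidazol-1-ylcarbothioyl) derivative of 21 | COC(=O)CC[C@@H]1C(=C)CC[C@H]2[C@@]1(C)CC[C@@H](OC(=S)n3ccnc3)[C@]2(C)CO[Si](c4ccccc4)(c4ccccc4)C(C)(C)C | intermediate
23 | methyl (4S,5S,9R,10S)-18-(TBDPS-oxy)-14,15,16-trinorlabd-8(17)-en-13-oate | COC(=O)CC[C@@H]1C(=C)CC[C@H]2[C@@]1(C)CCC[C@]2(C)CO[Si](c3ccccc3)(c3ccccc3)C(C)(C)C | intermediate
24 | (4S,5S,9R,10S)-N-methoxy-N-methyl-18-(TBDPS-oxy)-14,15,16-trinorlabd-8(17)-en-13-amide | CON(C)C(=O)CC[C@@H]1C(=C)CC[C@H]2[C@@]1(C)CCC[C@]2(C)CO[Si](c3ccccc3)(c3ccccc3)C(C)(C)C | intermediate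
25 | (4S,5S,9R,10S)-18-hydroxy-N-methoxy-N-methyl-14,15,16-trinorlabd-8(17)-en-13-amide | CON(C)C(=O)CC[C@@H]1C(=C)CC[C@H]2[C@@]1(C)CCC[C@]2(C)CO | intermediate
26 | (4S,5S,9R,10S)-N-methoxy-N-methyl-18-oxo-14,15,16-trinorlabd-8(17)-en-13-amide | CON(C)C(=O)CC[C@@H]1C(=C)CC[C@H]2[C@@]1(C)CCC[C@]2(C)C=O | intermediate
27 | (4S,5S,9R,10S)-13-[methoxy(methyl)amino]-13-oxo-14,15,16-trinorlabd-8(17)-en-18-oic acid | CON(C)C(=O)CC[C@@H]1C(=C)CC[C@H]2[C@@]1(C)CCC[C@]2(C)C(=O)O | intermediate
28 | methyl (4S,5S,9R,10S)-13-[methoxy(methyl)amino]-13-oxo-14,15,16-trinorlabd-8(17)-en-18-oate | CON(C)C(=O)CC[C@@H]1C(=C)CC[C@H]2[C@@]1(C)CCC[C@]2(C)C(=O)OC | intermediate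
29 | methyl (4S,5S,9R,10S)-13-oxo-16-norlabda-8(17),14-dien-18-oate | C=CC(=O)CC[C@@H]1C(=C)CC[C@H]2[C@@]1(C)CCC[C@]2(C)C(=O)OC | intermediate
30 | methyl (4S,5S,9R,10S,13RS)-13,16-epoxylabda-8(17),14-dien-18-oate | C=CC3(CO3)CC[C@@H]1C(=C)CC[C@H]2[C@@]1(C)CCC[C@]2(C)C(=O)OC | intermediate
31 | methyl (4S,5S,9R,10S,13R)-13,16-dihydroxylabda-8(17),14-dien-18-oate | C=C[C@@](O)(CO)CC[C@@H]1C(=C)CC[C@H]2[C@@]1(C)CCC[C@]2(C)C(=O)OC | target

## Step count and risks

Total step count: 22. Longest linear sequence: 22 steps (geranyl acetate to the target; the other three starting materials enter directly).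

**Step 12 (key bicyclisation).** The cascade may stop after ring A, or the activated oxirane may rearrange by hydride shift to a C3 ketone before C5 attacks, because the C18 oxygen lowers electron demand at C4 and the ester holds part of the Lewis acid. The fallback forms the same two bonds by a radical cascade; it sets out from 12 and comes back at 21.
- Coupling of 12 with MeMgBr under Fe(acac)3 catalysis (THF, −30 °C) would give methyl (2E,6E)-3,7-dimethyl-9-[(2R,3R)-3-(TBDPS-oxymethyl)-3-methyloxiran-2-yl]nona-2,6-dienoate F1.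
- Reduction with i-Bu2AlH would give the dienol F2, MsCl/Et3N its mesylate F3, and LiBr the allylic bromide F4.
- Alkylation of enolate 19 with F4 would give the silicon-free epoxy triene ester methyl (4E,8E)-5,9-dimethyl-11-[(2R,3R)-3-(TBDPS-oxymethyl)-3-methyloxiran-2-yl]undeca-4,8-dienoate F5.
- Cp2TiCl (trivalent titanium, from Cp2TiCl2 and Mn dust, THF, rt) would open the oxirane homolytically to the C4 radical. Two 6-endo radical closures and β-hydride loss from the C8 titanium alkyl toward C17 are expected to give 21; C4 then rests on the chair preference for equatorial CH2OTBDPS.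

**Step 22 (asymmetric hydrolysis).** Interconversion of the two diastereomeric π-allyl complexes may be slower than oxygen delivery, which would erode C13 control; attack at the terminal carbon C15 or β-hydride loss may also compete. The fallback sets C13 by a reagent-controlled epoxidation of an allylic alcohol; it sets out from 28 and comes back at 31.
- PMBOCH2Li (from PMBOCH2SnBu3 and n-BuLi, THF, −78 °C) would convert 28 into the PMB-oxymethyl ketone F6.
- Wittig methylenation (Ph3P=CH2) would give the PMB allyl ether F7, and DDQ would free the 2-substituted allylic alcohol F8.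
- Sharpless epoxidation with Ti(OiPr)4, diethyl L-(+)-tartrate and t-BuOOH should give the (13S)-13,14-epoxy alcohol F9; the C8=C17 alkene is not an allylic alcohol and is left alone.
- TBSCl/imidazole would give the silyl ether F10.
- Excess dimethylsulfonium methylide would open the oxirane at its CH2 carbon and eliminate to the vinyl carbinol, the (13R) TBS ether F11.
- Bu4NF would give 31.

**Step 21 (ylide epoxidation of the vinyl ketone).** The ylide may add in conjugate fashion (cyclopropanation), or the base may polymerise the enone. The fallback avoids the enone; it sets out from 28 and comes back at 30.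
- Chloromethyllithium (ICH2Cl, MeLi·LiBr, THF, −78 °C) would convert the Weinreb amide into the α-chloroketone F12.
- Vinylmagnesium bromide at −78 °C would give the chlorohydrin F13.
- K2CO3 in MeOH would close it to the vinyl epoxide 30.

## Further compounds

F1 | step 12 | methyl (2E,6E)-3,7-dimethyl-9-[(2R,3R)-3-(TBDPS-oxymethyl)-3-methyloxiran-2-yl]nona-2,6-dienoate | CC(C)(C)[Si](c1ccccc1)(c1ccccc1)OC[C@@]1(C)O[C@@H]1CC/C(C)=C/CC/C(C)=C/C(=O)OC
F2 | step 12 | (2E,6E)-3,7-dimethyl-9-[(2R,3R)-3-(TBDPS-oxymethyl)-3-methyloxiran-2-yl]nona-2,6-dien-1-ol | CC(C)(C)[Si](c1ccccc1)(c1ccccc1)OC[C@@]1(C)O[C@@H]1CC/C(C)=C/CC/C(C)=C/CO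
F3 | step 12 | methanesulfonate of F2 | CC(C)(C)[Si](c1ccccc1)(c1ccccc1)OC[C@@]1(C)O[C@@H]1CC/C(C)=C/CC/C(C)=C/COS(C)(=O)=O
F4 | step 12 | allylic bromide from F3 | CC(C)(C)[Si](c1ccccc1)(c1ccccc1)OC[C@@]1(C)O[C@@H]1CC/C(C)=C/CC/C(C)=C/CBr
F5 | step 12 | methyl (4E,8E)-5,9-dimethyl-11-[(2R,3R)-3-(TBDPS-oxymethyl)-3-methyloxiran-2-yl]undeca-4,8-dienoate | CC(C)(C)[Si](c1ccccc1)(c1ccccc1)OC[C@@]1(C)O[C@@H]1CC/C(C)=C/CC/C(C)=C/CCC(=O)OC
F6 | step 22 | methyl (4S,5S,9R,10S)-16-(PMB-oxy)-13-oxo-14,15-dinorlabd-8(17)-en-18-oate | COc1ccc(COCC(=O)CC[C@@H]2C(=C)CC[C@H]3[C@@]2(C)CCC[C@]3(C)C(=O)OC)cc1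
F7 | step 22 | methyl (4S,5S,9R,10S)-16-(PMB-oxy)-15-norlabda-8(17),13(14)-dien-18-oate | COc1ccc(COCC(=C)CC[C@@H]2C(=C)CC[C@H]3[C@@]2(C)CCC[C@]3(C)C(=O)OC)cc1
F8 | step 22 | methyl (4S,5S,9R,10S)-16-hydroxy-15-norlabda-8(17),13(14)-dien-18-oate | OCC(=C)CC[C@@H]1C(=C)CC[C@H]2[C@@]1(C)CCC[C@]2(C)C(=O)OC
F9 | step 22 | methyl (4S,5S,9R,10S,13S)-13,14-epoxy-16-hydroxy-15-norlabd-8(17)-en-18-oate | C3[C@@](O3)(CO)CC[C@@H]1C(=C)CC[C@H]2[C@@]1(C)CCC[C@]2(C)C(=O)OC
F10 | step 22 | 16-O-TBS ether of F9 | C3[C@@](O3)(CO[Si](C)(C)C(C)(C)C)CC[C@@H]1C(=C)CC[C@H]2[C@@]1(C)CCC[C@]2(C)C(=O)OC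
F11 | step 22 | methyl (4S,5S,9R,10S,13R)-13-hydroxy-16-(TBS-oxy)labda-8(17),14-dien-18-oate | C=C[C@@](O)(CO[Si](C)(C)C(C)(C)C)CC[C@@H]1C(=C)CC[C@H]2[C@@]1(C)CCC[C@]2(C)C(=O)OC
F12 | step 21 | methyl (4S,5S,9R,10S)-16-chloro-13-oxo-14,15-dinorlabd-8(17)-en-18-oate | ClCC(=O)CC[C@@H]1C(=C)CC[C@H]2[C@@]1(C)CCC[C@]2(C)C(=O)OC
F13 | step 21 | methyl (4S,5S,9R,10S,13RS)-16-chloro-13-hydroxylabda-8(17),14-dien-18-oate | C=CC(O)(CCl)CC[C@@H]1C(=C)CC[C@H]2[C@@]1(C)CCC[C@]2(C)C(=O)OC
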